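The readings were generated by integration for an exercise; noise was put on by code.

No run so far stood as cold as 60 °C, so the share in birch cannot be read off. With that the meeting opened, and the chair asked what carries from the two runs to the four new flasks.

the same everywhere: reagent 0.112 M

| charge | substrate | temperature | remark | time |
|---|---|---|---|---|
| Thursday's | 0.094 M | 72 °C | run made earlier |  |
| Sunday's | 0.21 M | 100 °C | run made earlier |  |
| birch | 0.14 M | 60 °C |  | 8.0 min |
| elm | 0.14 M |  | at 60 °C until 1.5 min, from then on at 110 °C | 8.0 min |
| cedar | 0.14 M | 85 °C |  | 8.0 min |
| ash | 0.14 M | 110 °C |  | 8.0 min |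

Thursday's run (percent of the substrate charged)

| time / min | target / % | side product / % |
|---|---|---|
| 0.500 | 70.1 | 15.9 |
| 0.667 | 71.8 | 15.8 |
| 1.00 | 76.4 | 16.7 |
| 1.33 | 79.2 | 17.9 |
| 2.00 | 78.4 | 16.3 |
| 3.00 | 79.3 | 18.0 |
| 6.00 | 81.9 | 16.5 |

Sunday's run (percent of the substrate charged)

| time / s | target / % | side product / % |
|---|---|---|
| 10.0 | 37.6 | 7.7 |
| 12.0 | 38.9 | 7.3 |
| 15.0 | 37.3 | 7.5 |
| 20.0 | 37.9 | 7.0 |
| 30.0 | 37.5 | 8.2 |
| 50.0 | 38.5 | 8.5 |
| 80.0 | 39.4 | 8.4 |

(readings scatter by 1 percentage point)

- the flask with the highest share of target in all that became target or side product ("all alike" if they lie within 1.5 percentage points) (birch / elm / cedar / ash / all alike)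
- share of target in all that became target or side product, birch
- share of target in all that became target or side product, elm
- share of target in all that became target or side product, cedar
- share of target in all that became target or side product, ash

- a species is counted by the substrate in it: one self-condensation product counts as two
- steps that have been proposed: substrate + reagent -> target; 2 substrate -> self-condensation product; substrate + 2 reagent -> side product

The first speaker noted that both proposed reagent steps take one substrate. So substrate cancels from side product per target, and a constant times the standing reagent remains. She read the last points: 0.201 side product per target on Thursday and 0.213 on Sunday, mean 0.207. Target plus twice the side product came to 96.4% and 105% of the reagent charge, so she took reagent as used up in both.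

The second speaker first put the mean reagent at 0.5 of the charge, which gave 3.70 L mol⁻¹. He put that back in. It makes reagent go quicker early on, so the mean met by each target came to 0.450 of the charge. Going round once more gave 4.11 L mol⁻¹, the split factor, side product per target for each molar of standing reagent (a selectivity factor).

The secretary's own reckoning followed. If reagent is the limiting reagent, a charge of 0.112 M gives a share of 83.0% and takes 0.0957 M of the 0.14 M substrate.

The forecaster gave 83.5% for birch (81.5% to 85.5%), 83.3% for elm (81.5% to 85.2%), 83.3% for cedar (81.7% to 85%) and 83.3% for ash (81.3% to 86%), so all alike. The stated ground was: “The selectivity therefore shows essentially no temperature dependence.”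

The flasks gave 83.0% in birch, 83.0% in elm, 83.7% in cedar and 84.2% in ash: all alike. The forecast held.

    substrate + reagent → target (k = 1.10 L mol⁻¹ s⁻¹, Ea = 46.0 kJ mol⁻¹)
    2 substrate → self-condensation product (k = 0.00420 L mol⁻¹ s⁻¹, Ea = 76.0 kJ mol⁻¹)
    substrate + 2 reagent → side product (k = 4.50 L² mol⁻² s⁻¹, Ea = 44.0 kJ mol⁻¹)
    (constants at 60 °C)

Birch ended with 0% reagent and 26.4% substrate, the case the split factor describes, and it reckons 83.0% there. In ash the self-condensation product reached 26.7% at 8.00 min, and that step makes no difference to the share in ash. Ash ended with 0% reagent, and this running short of reagent is part of what holds ash at 84.2%; without it ash gives 70.6%. A neighbour flask, birch with 0.045 M reagent, ended with 0% reagent; the factor reckons 91.9% for it, and it gave 92.0%.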